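## Retrosynthetic overview

- Target 27 ⇐ triol 25 (acetylation, PMB removal) ⇐ 6β-hydroxy enone 24 (hydroxyl-directed reduction) ⇐ dienone 19 (α-face reductions, allylic re-oxidation), in which the C6 ketone is masked as a silyl enol ether.
- Ring B of 19 is disconnected at C7–C8 and C9–C10 into cyclobutenone 11 and internal alkyne 18; the alkyne carbons become C8 (with its methyl) and C9 (with the whole C11–C15 chain).
- Enabling feature: C7 and the quaternary C10 are first joined directly in a four-membered ring C5=C6–C7(=O)–C10 fused to ring A. Its strained acyl–C(sp3) bond C7–C10 is the bond zerovalent nickel cleaves, and because C10 bears no hydrogen the ring-expanded dienone cannot aromatise.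
- 11 ⇐ 4π-closure of an α-silyloxy vinylketene ⇐ acid from the enol triflate of (4R,6R)-actinol 1 and ethyl glyoxylate 5; 18 ⇐ geraniol 12.
- Ring order: ring A from the chiral pool, then the temporary four-membered ring (step 6), then ring B by two-carbon ring expansion (step 12).

Key step: step 12

Remark on the chemistry: positions are given in labdane numbering (decalin C1–C10, side chain C11–C15 on C9); β is the face of the C10 methyl and α the opposite face. Compounds 1, 5 and 12 are assumed to be commercially available. Where C7 is a mixture of epimers (20–23), both are carried on because step 14 converges them.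

## Route

Step 1
Reactants: 1 (4R,6R)-4-hydroxy-2,2,6-trimethylcyclohexan-1-one
Product: 2 (4R,6R)-2,2,6-trimethyl-4-[(triethylsilyl)oxy]cyclohexan-1-one
Conditions: TESCl, imidazole, DMF, 0 °C → rt
Reagents that add atoms: chlorotriethylsilane, CC[Si](Cl)(CC)CC
Why: Routine silylation of the secondary alcohol; the triethylsilyl group is chosen so that it is lost together with the enol silyl ether in step 13.

Step 2
Reactants: 2 (4R,6R)-2,2,6-trimethyl-4-[(triethylsilyl)oxy]cyclohexan-1-one
Product: 4 (4R)-2,6,6-trimethyl-4-[(triethylsilyl)oxy]cyclohex-1-en-1-yl trifluoromethanesulfonate, via lithium enolate 3 (not isolated)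
Conditions: LiN(iPr)2, THF, −78 °C; then PhNTf2, −78 → 0 °C
Reagents that add atoms: N-phenylbis(trifluoromethanesulfonimide), O=S(=O)(N(c1ccccc1)S(=O)(=O)C(F)(F)F)C(F)(F)F
Why: Enol triflate formation by O-sulfonylation of the enolate; C6 is the only enolisable position because C2 is quaternary, so one regioisomer should form, and the C6 stereocentre (future C10) is deliberately erased.

Step 3
Reactants: 4 (4R)-2,6,6-trimethyl-4-[(triethylsilyl)oxy]cyclohex-1-en-1-yl trifluoromethanesulfonate; 5 ethyl glyoxylate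
Product: 6 ethyl 2-hydroxy-2-{(4R)-2,6,6-trimethyl-4-[(triethylsilyl)oxy]cyclohex-1-en-1-yl}acetate (both carbinol epimers)
Conditions: CrCl2, NiCl2 (2 mol %), DMF, rt
Reagents that add atoms: none
Why: Nozaki–Hiyama–Kishi coupling (nickel-catalysed activation of the alkenyl triflate, transmetalation to chromium, addition of the alkenylchromium species to the aldehyde), which tolerates hindered alkenyl triflates, esters and silyl ethers; the new carbinol centre (future C6) forms unselectively and later becomes sp2.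

Step 4
Reactants: 6 ethyl 2-hydroxy-2-{(4R)-2,6,6-trimethyl-4-[(triethylsilyl)oxy]cyclohex-1-en-1-yl}acetate
Product: 7 2-hydroxy-2-{(4R)-2,6,6-trimethyl-4-[(triethylsilyl)oxy]cyclohex-1-en-1-yl}acetic acid
Conditions: LiOH, THF–MeOH–H2O, rt; then 1 M HCl to pH 4, 0 °C
Reagents that add atoms: lithium hydroxide, [Li+].[OH-]
Why: Saponification of an α-hydroxy ester; the silyl ether and the tetrasubstituted alkene should be inert.

Step 5
Reactants: 7 2-hydroxy-2-{(4R)-2,6,6-trimethyl-4-[(triethylsilyl)oxy]cyclohex-1-en-1-yl}acetic acid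
Product: 8 tert-butyldimethylsilyl 2-[(tert-butyldimethylsilyl)oxy]-2-{(4R)-2,6,6-trimethyl-4-[(triethylsilyl)oxy]cyclohex-1-en-1-yl}acetate
Conditions: TBSOTf, 2,6-lutidine, CH2Cl2, 0 °C
Reagents that add atoms: tert-butyldimethylsilyl trifluoromethanesulfonate, CC(C)(C)[Si](C)(C)OS(=O)(=O)C(F)(F)F
Why: Silylation of both the hindered allylic hydroxyl and the carboxylic acid with a silyl triflate; the silyl ester is the neutral precursor of the acid chloride.

Step 6
Reactants: 8 tert-butyldimethylsilyl 2-[(tert-butyldimethylsilyl)oxy]-2-{(4R)-2,6,6-trimethyl-4-[(triethylsilyl)oxy]cyclohex-1-en-1-yl}acetate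
Product: 11 (4S,6S)-8-[(tert-butyldimethylsilyl)oxy]-2,2,6-trimethyl-4-[(triethylsilyl)oxy]bicyclo[4.2.0]oct-1(8)-en-7-one (ring A fused to the four-membered ring C5=C6–C7(=O)–C10; 10β-methyl, 2α-silyloxy), via acid chloride 9 (not isolated), via silyloxy vinylketene 10 (not isolated)
Conditions: (COCl)2, DMF (cat.), CH2Cl2, 0 °C → rt; then Et3N, toluene, 0 → 80 °C
Reagents that add atoms: none
Why: The silyl ester is converted into the acid chloride under neutral conditions, triethylamine removes the doubly activated (allylic, α-oxygenated) C6 hydrogen to give silyloxy vinylketene 10, and a thermal conrotatory 4π-electrocyclisation (the reverse of the well-known cyclobutenone ring opening, here pulled towards the ring by the ketene-destabilising oxygen substituent) forms C7–C10; because C7 must lie in the plane of C5=C6 the C10 methyl is forced axial on ring A, so the reversible closure should settle on the isomer with the C2 silyloxy group equatorial, i.e. 10β-methyl trans to the 2α-oxygen.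

Step 7
Reactants: 12 geraniol
Product: 13 1-({[(2E)-3,7-dimethylocta-2,6-dien-1-yl]oxy}methyl)-4-methoxybenzene (geranyl PMB ether)
Conditions: NaH, PMBCl, Bu4NI (cat.), THF–DMF, 0 °C → rt
Reagents that add atoms: 4-methoxybenzyl chloride, COc1ccc(CCl)cc1
Why: Williamson ether synthesis; the 2E alkene of geraniol becomes the 13E alkene of the target.

Step 8
Reactants: 13 geranyl PMB ether
Product: 14 3-{(3E)-5-[(4-methoxybenzyl)oxy]-3-methylpent-3-en-1-yl}-2,2-dimethyloxirane (racemic at the oxirane carbon)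
Conditions: mCPBA, CH2Cl2, −20 → 0 °C
Reagents that add atoms: 3-chloroperoxybenzoic acid, OOC(=O)c1cccc(Cl)c1
Why: Prilezhaev epoxidation, selective for the more electron-rich remote alkene because the other one is deactivated by the allylic ether oxygen; the epoxide configuration is irrelevant.

Step 9
Reactants: 14 3-{(3E)-5-[(4-methoxybenzyl)oxy]-3-methylpent-3-en-1-yl}-2,2-dimethyloxirane
Product: 15 (4E)-6-[(4-methoxybenzyl)oxy]-4-methylhex-4-enal
Conditions: H5IO6, THF–H2O, 0 °C
Reagents that add atoms: none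
Why: Periodic acid hydrolyses the epoxide (water at the tertiary carbon) and cleaves the resulting glycol (Malaprade-type cleavage) to the aldehyde, whose oxygen is the former epoxide oxygen.

Step 10
Reactants: 15 (4E)-6-[(4-methoxybenzyl)oxy]-4-methylhex-4-enal
Product: 16 1-methoxy-4-({[(2E)-3-methylhept-2-en-6-yn-1-yl]oxy}methyl)benzene
Conditions: dimethyl (1-diazo-2-oxopropyl)phosphonate, K2CO3, MeOH, 0 °C → rt
Reagents that add atoms: dimethyl (1-diazo-2-oxopropyl)phosphonate, CC(=O)C(=[N+]=[N-])P(=O)(OC)OC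
Why: Seyferth–Gilbert homologation in the Ohira–Bestmann form converts the aldehyde into the terminal alkyne under mild basic conditions that leave the E-alkene and the ether untouched.

Step 11
Reactants: 16 1-methoxy-4-({[(2E)-3-methylhept-2-en-6-yn-1-yl]oxy}methyl)benzene
Product: 18 1-methoxy-4-({[(2E)-3-methyloct-2-en-6-yn-1-yl]oxy}methyl)benzene, via lithium acetylide 17 (not isolated)
Conditions: nBuLi, THF, −78 °C; then MeI, −78 °C → rt
Reagents that add atoms: iodomethane, CI
Why: C-methylation of the lithium acetylide (SN2 on iodomethane) gives the internal alkyne whose two sp carbons become C8 and C9.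

Step 12
Reactants: 11 cyclobutenone (4S,6S)-8-[(tert-butyldimethylsilyl)oxy]-2,2,6-trimethyl-4-[(triethylsilyl)oxy]bicyclo[4.2.0]oct-1(8)-en-7-one; 18 1-methoxy-4-({[(2E)-3-methyloct-2-en-6-yn-1-yl]oxy}methyl)benzene
Product: 19 6-[(tert-butyldimethylsilyl)oxy]-15-[(4-methoxybenzyl)oxy]-2α-[(triethylsilyl)oxy]labda-5,8,13E-trien-7-one (10β-methyl)
Conditions: Ni(cod)2 (10 mol %), PPh3 (20 mol %), toluene, 25 → 60 °C
Reagents that add atoms: none
Why: Proposed new method: zerovalent nickel should insert oxidatively into the strained acyl–C(sp3) bond C7–C10 of 11 to give a nickelacyclopentenone (equally an η4-vinylketene complex), the alkyne then inserts into the Ni–acyl bond (C7–C8) and C(sp2)–C(sp3) reductive elimination from the seven-membered nickelacycle forms C9–C10 and releases the catalyst. The closest known reactions are the nickel-catalysed union of cyclobutenones with alkynes, which ends in phenols because the sp3 ring carbon there carries hydrogen, and the nickel-catalysed alkyne insertion into cyclobutanones and azetidinones; new here are the quaternary, ring-fused C10 (so the cross-conjugated dienone is the end product) and the silyloxy group on C6. Ring B is the only ring closed, and it closes by two-carbon ring expansion of the four-membered ring, a formal [4+2] of the C10–C5=C6–C7 unit with C8≡C9. The only stereocentre at stake is C10: nickel stays on the face on which it broke C7–C10, so C9 should replace C7 with retention, and the same outcome is favoured independently because the planar ring B forces the C10 methyl axial on ring A, which is strain-free only with the C2 silyloxy group equatorial (methyl β, oxygen α). The step needs site selectivity in bond cleavage (C7–C10 over C6–C7, secured by the sp3 versus sp2 carbon and by allyl-type stabilisation at C10) and one orientation of the unsymmetrical alkyne (methyl-bearing carbon to C7); the argument for the latter is that the acyl carbon, crowded by the C6 silyloxy group, migrates to the alkyne carbon with the smaller substituent while the chain-bearing carbon stays on nickel and is delivered to C10, the small PPh3 ligand being chosen to preserve this substrate control, and this orientation is the least secure point.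

Step 13
Reactants: 19 6-[(tert-butyldimethylsilyl)oxy]-15-[(4-methoxybenzyl)oxy]-2α-[(triethylsilyl)oxy]labda-5,8,13E-trien-7-one
Product: 23 15-[(4-methoxybenzyl)oxy]labda-8,13E-diene-2α,6β,7-triol (5α-H; both C7 epimers), via dienol 20 (not isolated), via hydroxy ketone 21 (not isolated), via monosilyl diol 22 (not isolated)
Conditions: NaBH4, THF–MeOH, 0 °C; then TBAF, NaBH4, 0 °C → rt
Reagents that add atoms: none
Why: NaBH4 first reduces the cross-conjugated C7 ketone in the 1,2-sense (both β-carbons are fully substituted), fluoride then cleaves the enol silyl ether, the enolate is protonated at C5 from the α-face (β-face shielded by the C10 and 4β methyls; also the thermodynamic trans ring fusion) and the unveiled C6 ketone is reduced in situ from the same open α-face to the axial 6β-alcohol before an α-ketol shift can intervene, the triethylsilyl ether being lost last.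

Step 14
Reactants: 23 15-[(4-methoxybenzyl)oxy]labda-8,13E-diene-2α,6β,7-triol
Product: 24 2α,6β-dihydroxy-15-[(4-methoxybenzyl)oxy]labda-8,13E-dien-7-one
Conditions: MnO2, CH2Cl2, rt
Reagents that add atoms: none
Why: Activated MnO2 oxidises only the allylic C7 alcohol (both epimers converge on one enone); the non-allylic C2 and C6 hydroxyls and the PMB ether should be inert.

Step 15
Reactants: 24 2α,6β-dihydroxy-15-[(4-methoxybenzyl)oxy]labda-8,13E-dien-7-one
Product: 25 15-[(4-methoxybenzyl)oxy]labda-8,13E-diene-2α,6β,7α-triol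
Conditions: Me4NBH(OAc)3, MeCN–AcOH, −20 °C → rt
Reagents that add atoms: none
Why: Hydroxyl-directed reduction (Evans–Saksena type): the axial 6β-hydroxyl exchanges onto boron and delivers hydride intramolecularly to the β-face of the C7 carbonyl, giving the 7α-alcohol (trans-diaxial 6β,7α-diol), while the enone is inert to external triacetoxyborohydride.

Step 16
Reactants: 25 15-[(4-methoxybenzyl)oxy]labda-8,13E-diene-2α,6β,7α-triol
Product: 26 2α,6β,7α-triacetoxy-15-[(4-methoxybenzyl)oxy]labda-8,13E-diene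
Conditions: Ac2O, DMAP, pyridine, 40 °C
Reagents that add atoms: acetic anhydride, CC(=O)OC(C)=O
Why: DMAP-catalysed acetylation of the three secondary hydroxyls (the hindered axial 6β-hydroxyl needs the nucleophilic catalyst and gentle warming), while the primary C15 oxygen stays masked as the PMB ether.

Step 17
Reactants: 26 2α,6β,7α-triacetoxy-15-[(4-methoxybenzyl)oxy]labda-8,13E-diene
Product: 27 2α,6β,7α-triacetoxylabda-8,13E-dien-15-ol (target)
Conditions: DDQ, CH2Cl2–pH 7 buffer, 0 °C
Reagents that add atoms: none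
Why: Oxidative cleavage of the PMB ether by DDQ (benzylic hydride abstraction, hydrolysis of the oxocarbenium ion) under buffered conditions should free the primary allylic alcohol without touching the three acetates or the tetrasubstituted alkene.

## Compound list

1 | (4R,6R)-4-hydroxy-2,2,6-trimethylcyclohexan-1-one (actinol) | O[C@H]1CC(C)(C)C(=O)[C@H](C)C1 | starting material
2 | (4R,6R)-2,2,6-trimethyl-4-[(triethylsilyl)oxy]cyclohexan-1-one | CC[Si](CC)(CC)O[C@H]1CC(C)(C)C(=O)[C@H](C)C1 | intermediate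
3 | lithium (4R)-2,6,6-trimethyl-4-[(triethylsilyl)oxy]cyclohex-1-en-1-olate | [Li+].CC[Si](CC)(CC)O[C@H]1CC(C)(C)C([O-])=C(C)C1 | intermediate
4 | (4R)-2,6,6-trimethyl-4-[(triethylsilyl)oxy]cyclohex-1-en-1-yl trifluoromethanesulfonate | CC[Si](CC)(CC)O[C@H]1CC(C)(C)C(OS(=O)(=O)C(F)(F)F)=C(C)C1 | intermediate
5 | ethyl glyoxylate (ethyl 2-oxoacetate) | CCOC(=O)C=O | starting material
6 | ethyl 2-hydroxy-2-{(4R)-2,6,6-trimethyl-4-[(triethylsilyl)oxy]cyclohex-1-en-1-yl}acetate (carbinol epimers) | CC[Si](CC)(CC)O[C@H]1CC(C)(C)C(C(O)C(=O)OCC)=C(C)C1 | intermediate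
7 | 2-hydroxy-2-{(4R)-2,6,6-trimethyl-4-[(triethylsilyl)oxy]cyclohex-1-en-1-yl}acetic acid | CC[Si](CC)(CC)O[C@H]1CC(C)(C)C(C(O)C(O)=O)=C(C)C1 | intermediate
8 | tert-butyldimethylsilyl 2-[(tert-butyldimethylsilyl)oxy]-2-{(4R)-2,6,6-trimethyl-4-[(triethylsilyl)oxy]cyclohex-1-en-1-yl}acetate | CC[Si](CC)(CC)O[C@H]1CC(C)(C)C(C(O[Si](C)(C)C(C)(C)C)C(=O)O[Si](C)(C)C(C)(C)C)=C(C)C1 | intermediate
9 | 2-[(tert-butyldimethylsilyl)oxy]-2-{(4R)-2,6,6-trimethyl-4-[(triethylsilyl)oxy]cyclohex-1-en-1-yl}acetyl chloride | CC[Si](CC)(CC)O[C@H]1CC(C)(C)C(C(O[Si](C)(C)C(C)(C)C)C(Cl)=O)=C(C)C1 | intermediate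
10 | 2-[(tert-butyldimethylsilyl)oxy]-2-{(4R)-2,6,6-trimethyl-4-[(triethylsilyl)oxy]cyclohex-1-en-1-yl}ethen-1-one (silyloxy vinylketene) | CC[Si](CC)(CC)O[C@H]1CC(C)(C)C(C(O[Si](C)(C)C(C)(C)C)=C=O)=C(C)C1 | intermediate
11 | (4S,6S)-8-[(tert-butyldimethylsilyl)oxy]-2,2,6-trimethyl-4-[(triethylsilyl)oxy]bicyclo[4.2.0]oct-1(8)-en-7-one | CC[Si](CC)(CC)O[C@H]1CC(C)(C)C2=C(O[Si](C)(C)C(C)(C)C)C(=O)[C@@]2(C)C1 | intermediate
12 | geraniol, (2E)-3,7-dimethylocta-2,6-dien-1-ol | CC(C)=CCC/C(C)=C/CO | starting material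
13 | 1-({[(2E)-3,7-dimethylocta-2,6-dien-1-yl]oxy}methyl)-4-methoxybenzene | CC(C)=CCC/C(C)=C/COCc1ccc(OC)cc1 | intermediate
14 | 3-{(3E)-5-[(4-methoxybenzyl)oxy]-3-methylpent-3-en-1-yl}-2,2-dimethyloxirane (racemic) | CC1(C)OC1CC/C(C)=C/COCc1ccc(OC)cc1 | intermediate
15 | (4E)-6-[(4-methoxybenzyl)oxy]-4-methylhex-4-enal | O=CCC/C(C)=C/COCc1ccc(OC)cc1 | intermediate
16 | 1-methoxy-4-({[(2E)-3-methylhept-2-en-6-yn-1-yl]oxy}methyl)benzene | C#CCC/C(C)=C/COCc1ccc(OC)cc1 | intermediate
17 | lithium acetylide of 16 | [Li+].[C-]#CCC/C(C)=C/COCc1ccc(OC)cc1 | intermediate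
18 | 1-methoxy-4-({[(2E)-3-methyloct-2-en-6-yn-1-yl]oxy}methyl)benzene | CC#CCC/C(C)=C/COCc1ccc(OC)cc1 | intermediate
19 | 6-[(tert-butyldimethylsilyl)oxy]-15-[(4-methoxybenzyl)oxy]-2α-[(triethylsilyl)oxy]labda-5,8,13E-trien-7-one | CC[Si](CC)(CC)O[C@H]1CC(C)(C)C2=C(O[Si](C)(C)C(C)(C)C)C(=O)C(C)=C(CC/C(C)=C/COCc3ccc(OC)cc3)[C@@]2(C)C1 | intermediate
20 | 6-[(tert-butyldimethylsilyl)oxy]-15-[(4-methoxybenzyl)oxy]-2α-[(triethylsilyl)oxy]labda-5,8,13E-trien-7-ol (C7 epimers) | CC[Si](CC)(CC)O[C@H]1CC(C)(C)C2=C(O[Si](C)(C)C(C)(C)C)C(O)C(C)=C(CC/C(C)=C/COCc3ccc(OC)cc3)[C@@]2(C)C1 | intermediate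
21 | 7-hydroxy-15-[(4-methoxybenzyl)oxy]-2α-[(triethylsilyl)oxy]labda-8,13E-dien-6-one (5α-H; C7 epimers) | CC[Si](CC)(CC)O[C@H]1CC(C)(C)[C@@H]2C(=O)C(O)C(C)=C(CC/C(C)=C/COCc3ccc(OC)cc3)[C@@]2(C)C1 | intermediate
22 | 15-[(4-methoxybenzyl)oxy]-2α-[(triethylsilyl)oxy]labda-8,13E-diene-6β,7-diol (C7 epimers) | CC[Si](CC)(CC)O[C@H]1CC(C)(C)[C@@H]2[C@H](O)C(O)C(C)=C(CC/C(C)=C/COCc3ccc(OC)cc3)[C@@]2(C)C1 | intermediate
23 | 15-[(4-methoxybenzyl)oxy]labda-8,13E-diene-2α,6β,7-triol (C7 epimers) | O[C@H]1CC(C)(C)[C@@H]2[C@H](O)C(O)C(C)=C(CC/C(C)=C/COCc3ccc(OC)cc3)[C@@]2(C)C1 | intermediate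
24 | 2α,6β-dihydroxy-15-[(4-methoxybenzyl)oxy]labda-8,13E-dien-7-one | O[C@H]1CC(C)(C)[C@@H]2[C@H](O)C(=O)C(C)=C(CC/C(C)=C/COCc3ccc(OC)cc3)[C@@]2(C)C1 | intermediate
25 | 15-[(4-methoxybenzyl)oxy]labda-8,13E-diene-2α,6β,7α-triol | O[C@H]1CC(C)(C)[C@@H]2[C@H](O)[C@@H](O)C(C)=C(CC/C(C)=C/COCc3ccc(OC)cc3)[C@@]2(C)C1 | intermediate
26 | 2α,6β,7α-triacetoxy-15-[(4-methoxybenzyl)oxy]labda-8,13E-diene | CC(=O)O[C@H]1CC(C)(C)[C@@H]2[C@H](OC(C)=O)[C@@H](OC(C)=O)C(C)=C(CC/C(C)=C/COCc3ccc(OC)cc3)[C@@]2(C)C1 | intermediate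
27 | 2α,6β,7α-triacetoxylabda-8,13E-dien-15-ol (CNP0305346.2) | CC(=O)O[C@H]1CC(C)(C)[C@@H]2[C@H](OC(C)=O)[C@@H](OC(C)=O)C(C)=C(CC/C(C)=C/CO)[C@@]2(C)C1 | target

## Step count and risks

Total step count: 17. Longest linear sequence: 12 steps (steps 1–6 and 12–17); the alkyne branch (steps 7–11) joins at step 12.

Steps most likely to fail:

1. Step 12 (proposed new method). What may go wrong: insertion of the alkyne in the opposite orientation, β-hydride loss or decarbonylation from the nickelacycle, alkyne oligomerisation, or a stalled reductive elimination at the quaternary carbon. Fallback with known chemistry, setting out from 18 and 11 and returning at 19: hydrozirconation of 18 with Cp2Zr(H)Cl (equilibrated so that zirconium sits on the methyl-bearing carbon) and iodinolysis should give the (E)-alkenyl iodide F1, which fixes the regiochemistry by construction. Iodine–lithium exchange (tBuLi, −78 °C) and 1,2-addition of the alkenyllithium to the C7 carbonyl of 11 gives a cyclobutenolate. On warming it should undergo oxy-anion-accelerated 4π ring opening (oxide outward, alkenyl inward) and 6π-electrocyclisation (C9–C10), and trapping the enolate with TMSCl gives the bis-silyl dienol ether F2. Saegusa–Ito dehydrogenation with Pd(OAc)2 (divalent palladium) in MeCN should then give 19.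

2. Step 6. What may go wrong: a 1,5-hydrogen shift of the vinylketene to a dienal, ketene oligomerisation, or an unfavourable or slow ring closure. Fallback that avoids the four-membered ring, setting out from 8 and returning at 19: 8 is converted into acid chloride 9 as in step 6 and intercepted with N,O-dimethylhydroxylamine and Et3N to give the Weinreb amide F3. The alkenyllithium made from the alkenyl iodide F1 (from 18, as above) acylates cleanly to the dienone F4. Soft enolisation (TMSOTf, Et3N) gives the silyloxy triene F5, whose thermal 6π-electrocyclisation (toluene, 110 °C) forms C9–C10 and gives the bis-silyl dienol ether F2. Saegusa–Ito oxidation (Pd(OAc)2, MeCN) then gives 19.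

3. Step 13. What may go wrong: α-ketol shift of the unmasked 7-hydroxy-6-ketone before it is reduced, incomplete facial control in the C5 protonation or C6 hydride delivery, or acid-induced rearrangement of the bis-allylic alcohol on work-up. Fallback that blocks the ketol shift by acylation, setting out from 19 and returning at 23: the C7 ketone is reduced alone (NaBH4, CeCl3·7H2O, MeOH, −40 °C) and dienol 20 is isolated and acetylated (Ac2O, DMAP) to the dienyl acetate F6. Buffered fluoride (TBAF–AcOH, THF, −20 °C) unmasks only the enol silyl ether to give the acetoxy ketone F7, which cannot isomerise. NaBH4 reduction from the α-face gives the hydroxy acetate F8, and methanolysis of the acetate (K2CO3, MeOH) followed by TBAF gives 23.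

## Further compounds

F1 | step 12 | 1-({[(2E,6E)-7-iodo-3-methylocta-2,6-dien-1-yl]oxy}methyl)-4-methoxybenzene | C/C(I)=C\CC/C(C)=C/COCc1ccc(OC)cc1
F2 | step 12 | 6-[(tert-butyldimethylsilyl)oxy]-15-[(4-methoxybenzyl)oxy]-2α-[(triethylsilyl)oxy]-7-[(trimethylsilyl)oxy]labda-5,7,13E-triene (C9 epimers) | CC[Si](CC)(CC)O[C@H]1CC(C)(C)C2=C(O[Si](C)(C)C(C)(C)C)C(O[Si](C)(C)C)=C(C)C(CC/C(C)=C/COCc3ccc(OC)cc3)[C@@]2(C)C1
F3 | step 6 | 2-[(tert-butyldimethylsilyl)oxy]-N-methoxy-N-methyl-2-{(4R)-2,6,6-trimethyl-4-[(triethylsilyl)oxy]cyclohex-1-en-1-yl}acetamide | CC[Si](CC)(CC)O[C@H]1CC(C)(C)C(C(O[Si](C)(C)C(C)(C)C)C(=O)N(C)OC)=C(C)C1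
F4 | step 6 | (3E,7E)-1-[(tert-butyldimethylsilyl)oxy]-9-[(4-methoxybenzyl)oxy]-3,7-dimethyl-1-{(4R)-2,6,6-trimethyl-4-[(triethylsilyl)oxy]cyclohex-1-en-1-yl}nona-3,7-dien-2-one | CC[Si](CC)(CC)O[C@H]1CC(C)(C)C(C(O[Si](C)(C)C(C)(C)C)C(=O)/C(C)=C/CC/C(C)=C/COCc2ccc(OC)cc2)=C(C)C1
F5 | step 6 | trimethylsilyl dienol ether of F4, (3E,7E)-1-[(tert-butyldimethylsilyl)oxy]-9-[(4-methoxybenzyl)oxy]-3,7-dimethyl-1-{(4R)-2,6,6-trimethyl-4-[(triethylsilyl)oxy]cyclohex-1-en-1-yl}-2-[(trimethylsilyl)oxy]nona-1,3,7-triene | CC[Si](CC)(CC)O[C@H]1CC(C)(C)C(C(O[Si](C)(C)C(C)(C)C)=C(O[Si](C)(C)C)/C(C)=C/CC/C(C)=C/COCc2ccc(OC)cc2)=C(C)C1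
F6 | step 13 | 7-acetoxy-6-[(tert-butyldimethylsilyl)oxy]-15-[(4-methoxybenzyl)oxy]-2α-[(triethylsilyl)oxy]labda-5,8,13E-triene (C7 epimers) | CC[Si](CC)(CC)O[C@H]1CC(C)(C)C2=C(O[Si](C)(C)C(C)(C)C)C(OC(C)=O)C(C)=C(CC/C(C)=C/COCc3ccc(OC)cc3)[C@@]2(C)C1
F7 | step 13 | 7-acetoxy-15-[(4-methoxybenzyl)oxy]-2α-[(triethylsilyl)oxy]labda-8,13E-dien-6-one (5α-H; C7 epimers) | CC[Si](CC)(CC)O[C@H]1CC(C)(C)[C@@H]2C(=O)C(OC(C)=O)C(C)=C(CC/C(C)=C/COCc3ccc(OC)cc3)[C@@]2(C)C1
F8 | step 13 | 7-acetoxy-15-[(4-methoxybenzyl)oxy]-2α-[(triethylsilyl)oxy]labda-8,13E-dien-6β-ol (C7 epimers) | CC[Si](CC)(CC)O[C@H]1CC(C)(C)[C@@H]2[C@H](O)C(OC(C)=O)C(C)=C(CC/C(C)=C/COCc3ccc(OC)cc3)[C@@]2(C)C1
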